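**Route to CNP0189964.2 (3‑O‑angeloyl drimane‑8‑ol 11‑umbelliferyl ether) by quinone Diels–Alder annulation of ring A**

## Analysis of the target

The target is a drimane-type sesquiterpene ether of umbelliferone built on a trans-decalin. Ring A (C1–C5, C10) carries the angelate on O3 and the gem-dimethyl group on C4; ring B (C5–C10) carries a methyl and a tertiary hydroxyl on C8, the angular methyl on C10 and, on C9, the C11 methylene bound to O7 of the coumarin. There are five stereocentres, (3R,5S,8S,9R,10R) in drimane numbering. H5 is anti to the C10 methyl; O3, the C8 methyl and C11 lie on the face of the C10 methyl; H9 and the C8 hydroxyl lie on the other face, so O3, O8 and C11 are all equatorial. The decalin is the mirror image of the one in sclareol-derived drimanes, so the usual chiral pool gives the wrong enantiomer and absolute control must come from a catalyst. Sensitive groups are the (Z)-2-methylbut-2-enoate (isomerises to the E ester under nucleophilic acyl-transfer catalysis), the coumarin lactone (does not survive hydride reagents) and the tertiary alcohol, which is 1,3 to O11 and can dehydrate or close an oxetane if C11 is activated carelessly. The difficulty is congestion: quaternary C4 and C10 flank C5, C9 sits between quaternary C10 and fully substituted C8, and three contiguous ring-B centres must be set relative to C10. The route rests on two mappings: ring B (methyls on C8 and C10 on either side of C9, C6 para to C9) is a masked 2,6-dimethyl-1,4-benzoquinone, and C1–C4 with oxygen on C3 and two methyls on C4 is a 2-silyloxydiene with a dimethylated terminus. A [4+2] between the two closes ring A and creates C10 and C5.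

## Retrosynthetic reasoning

20 ⇒ 18 + 19. The O3–acyl bond is cut first. The angelate is geometrically labile and would not survive any reduction, so it goes on last. The forward acylation has to keep the Z alkene and distinguish secondary O3 from tertiary O8, which sterics do.

18 ⇒ 16 + 17. The C11–O bond to the coumarin oxygen is cut at the alkyl side. This keeps the lactone of 17 out of all hydride steps. The forward etherification has to pick the primary hydroxyl of triol 16; O3 is neopentyl-type secondary and O8 is tertiary.

16 ⇒ 15 ⇒ 14. The C7–H bond and then the epoxide C–O bonds are removed, leading back to the C7=C8 alkene of 14. The alkene and its methyl come directly from the quinone. The forward steps need oxygen delivery anti to the C10 methyl and hydride attack at C7, not C8.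

14 ⇒ 12 ⇒ 11. The C11–O and C9–H bonds are traced to the exocyclic alkene of 12, and the C9=C11 bond to the C9 carbonyl of 11, the second quinone carbonyl. Hydroboration on the rigid trans-decalin sets C9 by approach anti to the axial C10 methyl.

11 ⇒ 10. The C3–H bond is cut; the C3 ketone of 10 is the hydrolysed silyl enol ether of the diene component. The forward reduction must give the equatorial alcohol and leave the hindered C9 enone alone.

10 ⇒ 7 ⇒ 6 ⇒ 4. The C5–H and C6–H bonds are cut. The cycloaddition delivers 4 cis-fused with a carbonyl at C6; the target is trans-fused and has CH2 at C6. Equilibration of 4 through its C5 enol cannot be relied on. The cis isomer lets quaternary C4 sit axial on the flat ene-dione ring, away from the C6 carbonyl, and avoids the syn-axial C4/C10 methyl contact that the trans isomer must accept, so cis is expected to be at least as stable. The C6 carbonyl is therefore used to erase C5 (enol triflate 6), the triflate is reduced to dienone 7, and C5 is reset by a dissolving-metal reduction, whose protonation gives the trans fusion independently of product stability. Three steps then do both jobs.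

4 ⇒ 2 + 3. The C4–C5 and C1–C10 bonds are cut in a retro-[4+2]. No other cut gives two components that together hold all fourteen ring carbons, all four methyls and three of the oxygens. The forward reaction must join the CMe2 terminus of 2 to the unsubstituted alkene carbon of 3 and select one enantiotopic face of the quinone alkene.

2 ⇒ 1. The O–Si bond is cut; 1 has a single enolisable position, so silylation can give only 2.

## Alternatives that were turned down

Alternative 1: ring B closed by an Ireland–Claisen ring contraction.
- Disconnection: the C9–C10 bond. In the reverse sense a C6–O bond is restored, so ring B is stored as the six-membered lactone A2, with the C11 carboxyl esterified to O6 and C6 attached to a cyclohexene holding the C5=C10 alkene, the C4 methyls and a C3 ketal.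
- Forward key step: A2 is silylated twice (lactone enolate and O8; LDA, Me3SiCl) and warmed. The [3,3] shift forms C9–C10, breaks C6–O and gives acid A1 with ring B closed, a C5=C6 alkene and the carboxyl on C9.
- For it: quaternary C10 is made with chirality transfer from C6, and the C8 tertiary alcohol and C11 at the carboxyl level are present from the outset. The methylenation, hydroboration and epoxide steps of the chosen route are not needed, so on ring-B functionality this plan is the stronger one.
- Against it: the new bond must form at a fully substituted alkene carbon next to the gem-dimethyl group, through the boat-like array the lactone enforces, which pushes C7 against the C10 methyl. The enolate carries a β-silyloxy group and can eliminate instead. A1 has the wrong configuration at C9 and a C5=C6 alkene, so two centres remain to be corrected (C9 by ester epimerisation, C5 by hydrogenation between two quaternary carbons) and the acid must be reduced. A2 itself needs C6 and C8 set in enantiopure form.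
- Comparison: the chosen route reaches its bicyclic intermediate in two steps from purchased compounds with one asymmetric event and sets C9 and C8 by additions to a rigid trans-decalin. It gives up the pre-installed oxidation pattern of ring B.

Alternative 2: Birch dearomatisation, hydroxyl-directed cyclopropanation, angular methyl by strain release.
- Disconnection: the C10 methyl is traced to the CH2 of a C5–C10 cyclopropane and ring A to an aryl methyl ether ring, so the synthesis would start from a bicyclic aryl ether already carrying the C8 and C9 substituents.
- Forward key step: the tetrasubstituted C5=C10 alkene of the Birch-derived ketal A4 is cyclopropanated with Et2Zn/CH2I2 under direction of the C11 hydroxyl to give A3. Later opening of the three-membered ring turns its CH2 into the C10 methyl.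
- For it: every reaction type is classical, delivery from the C11 hydroxyl puts the future methyl on the face of C11 as required, and C8/C9 can be fixed early. In reliability of the single steps and in the C9/C10 relationship it is stronger than the chosen plan.
- Against it: A3 has no methyls on C4. They must be added after cyclopropane opening by double alkylation of the resulting enone, which shifts the alkene to C5=C6 and leaves C5 to a hindered reduction, the same problem as in the chosen route but met much later. Ketal, silyl ether and redox changes at C3 push the count past twenty steps.
- Comparison: the chosen route brings C4 with both methyls and C10 with its methyl in the two cycloaddition partners and is far more convergent. It pays with one unprecedented step.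

Alternative 3: three-component Michael–Michael–Dieckmann annulation of ring A.
- Disconnection: C4–C5, C1–C10 and C2–C3, back to 2-methylcyclohex-2-enone A6 (ring B with the C9 carbonyl and C10 methyl), the ketene silyl acetal of phenyl isobutyrate A8 (C3, C4 and the gem-dimethyl group) and methyl acrylate A7 (C1, C2).
- Forward key step: A8 adds to C5 of A6 (Mukaiyama–Michael), MeLi releases the C10 enolate, which adds to A7, and the new ester enolate closes on the phenyl ester to give keto ester A5.
- For it: three bonds, both quaternary carbons and a trans ring fusion arise in one flask from bulk chemicals, and no correction at C5 is needed. On that point it is stronger than the chosen route.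
- Against it: A5 is racemic unless the first conjugate addition, of a fully substituted ketene acetal to an α-substituted enone, can be made enantioselective. Alkylation of the C10 enolate next to the new quaternary substituent on C5 is very congested. Ring B arrives as a bare cyclohexanone, so the C8 methyl, the C7=C8 unsaturation and all later ring-B steps still lie ahead, and the C2 ester must be removed.
- Comparison: the quinone of the chosen route supplies both ring-B methyls, the C9 carbonyl and the alkene for the C8 hydroxyl in one purchased compound, and the absolute configuration is set in the same step. The alternative's advantage at C5 does not make up for the missing ring-B substituents and enantiocontrol.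

Key step: step 2

Assumption: the target is the (3R,5S,8S,9R,10R) enantiomer; the catalyst in step 2 is written as the (S)-prolinol-derived antipode, and its mirror image is used if the sense of induction proves opposite. Names use drimane locants for constitution only; configuration is given by the CIP descriptors and the SMILES.

## Steps

Step 1
Reactants: 1 4-methylpent-1-en-3-one (isopropyl vinyl ketone)
Product: 2 3-(tert-butyldimethylsilyloxy)-4-methylpenta-1,3-diene
Conditions: t-BuMe2SiOTf, Et3N, Et2O, 0 → 23 °C
Reagents that add atoms: tert-butyldimethylsilyl trifluoromethanesulfonate, CC(C)(C)[Si](C)(C)OS(=O)(=O)C(F)(F)F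
Why: Soft enolisation and O-silylation of a ketone (silyl enol ether formation); the isopropyl methine is the only enolisable position, so the tetrasubstituted enol ether forms without regio- or geometric isomers and the vinyl group remains as the second diene alkene.

Step 2
Reactants: 2 3-(tert-butyldimethylsilyloxy)-4-methylpenta-1,3-diene; 3 2,6-dimethyl-1,4-benzoquinone
Product: 4 cis-fused adduct (4aS,8aR)-6-(tert-butyldimethylsilyloxy)-2,5,5,8a-tetramethyl-4a,5,8,8a-tetrahydronaphthalene-1,4-dione (drimane numbering 5S,10R; H5 and the C10 methyl on the same face; silyl enol ether C2=C3; ene-dione C6(=O)–C7=C8(CH3)–C9(=O))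
Conditions: B-(o-tolyl)oxazaborolidine of (S)-α,α-diphenylprolinol·HN(SO2CF3)2 (20 mol %), CH2Cl2, −78 → −40 °C; Et3N quench
Reagents that add atoms: none
Why: Proposed new method: a normal-demand, Lewis-acid-accelerated [4+2] in which the protonated oxazaborolidine lowers the quinone LUMO, the electron-rich CMe2 terminus of the silyl enol ether bonds first to the unsubstituted quinone carbon (future C5) and the CH2 terminus then closes on the methyl-bearing carbon (future C10); the closest known reaction type is the oxazaborolidinium-catalysed enantioselective Diels–Alder reaction of substituted benzoquinones with 2-silyloxybutadienes, which has not been shown with a fully substituted diene terminus or in this orientation. Ring A closes suprafacially on one quinone alkene (concerted and asynchronous; in the stepwise limit a Mukaiyama–Michael addition followed by 6-endo-trig closure of the boron enolate carbon C10 on C1 of the silyloxyallyl cation), so H5 and the C10 methyl come out cis. The absolute configuration at C10, and with it at C5, is set by the catalyst, which shields one enantiotopic face of the quinone alkene; the two quinone alkenes are homotopic, so only the face matters. The step needs regioselectivity, and the substrate secures it twice: joining the CMe2 terminus to the methyl-bearing carbon would create adjacent quaternary carbons, and both methyls donate vinylogously to the hydrogen-flanked carbonyl, so the methyl-flanked carbonyl (future C9) is the more electron-poor and makes future C5 the more electrophilic alkene carbon. The open point is the binding site: on the methyl-flanked oxygen polarisation and sterics agree but the usual α-C–H contact to the catalyst is missing, and on the more basic hydrogen-flanked oxygen that contact exists but the polarisation opposes the sterically enforced orientation, so rate and enantioselectivity have to be established. The uncatalysed background is negligible at low temperature because the cis methyl of the diene disfavours its s-cis conformer, and a second cycloaddition on the trisubstituted, quaternary-flanked alkene of 4 is not expected. Quenching with Et3N before warming protects the silyl enol ether from the acidic catalyst.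

Step 3
Reactants: 4 cis-fused adduct
Product: 6 dienyl triflate (8aR)-6-(tert-butyldimethylsilyloxy)-2,5,5,8a-tetramethyl-1-oxo-1,5,8,8a-tetrahydronaphthalen-4-yl trifluoromethanesulfonate, via potassium C5 enolate 5 (not isolated)
Conditions: KN(SiMe3)2, THF, −78 °C; then PhN(SO2CF3)2, −78 → 0 °C
Reagents that add atoms: N-phenylbis(trifluoromethanesulfonimide), O=S(=O)(N(c1ccccc1)S(=O)(=O)C(F)(F)F)C(F)(F)F
Why: Kinetic α′-deprotonation of an enone (C5–H is the only α-hydrogen of the ene-dione) and O-sulfonylation give the cross-conjugated enol triflate; this deletes the cis C5 centre, which equilibration cannot be trusted to invert, and activates the C6–O bond for removal. The ring-A silyl enol ether is inert to the amide base.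

Step 4
Reactants: 6 dienyl triflate
Product: 7 dienone (8aR)-6-(tert-butyldimethylsilyloxy)-2,5,5,8a-tetramethyl-8,8a-dihydronaphthalen-1(5H)-one (drimane numbering: 5,7-dien-9-one, 10R)
Conditions: Pd(OAc)2 (5 mol %), PPh3, HCO2H, n-Bu3N, DMF, 50 °C, dark
Reagents that add atoms: none
Why: Palladium-catalysed formate reduction of an enol triflate (oxidative addition to zerovalent palladium, formate exchange, decarboxylation, reductive elimination) replaces C6–OTf by C6–H; the amine-buffered medium spares the silyl enol ether. The homoannular dienone is kept cold, dark and acid-free and is used at once.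

Step 5
Reactants: 7 dienone
Product: 10 trans-fused ene-dione (4aR,8aR)-2,5,5,8a-tetramethyl-4a,5,8,8a-tetrahydronaphthalene-1,6(4H,7H)-dione, via lithium dienolate 8 (not isolated), via deconjugated enone 9 (not isolated)
Conditions: Li, NH3/THF, t-BuOH (1 equiv), −78 °C; isoprene, NH4Cl; then 1 M HCl, THF, 23 °C
Reagents that add atoms: none
Why: Dissolving-metal (Birch-type) 1,6-reduction of a linear dienone: two electrons and one proton are taken up at the δ-carbon C5, and the resulting dienolate 8 resists further reduction until the quench. C5 is protonated perpendicular to the π system on the face away from the C10 methyl, through the chair-like trans-decalin arrangement, which places H5 anti to the methyl. Acid then hydrolyses the silyl enol ether to the C3 ketone and moves the alkene of 9 into conjugation (C7=C8), erasing the transient C8 centre.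

Step 6
Reactants: 10 trans-fused ene-dione
Product: 11 (4aR,6R,8aR)-6-hydroxy-2,5,5,8a-tetramethyl-4a,5,6,7,8,8a-hexahydronaphthalen-1(4H)-one (drimane numbering 3R,5R,10R; equatorial 3-OH on the face of the C10 methyl)
Conditions: NaBH4, MeOH/CH2Cl2, −40 → −20 °C
Reagents that add atoms: none
Why: Borohydride reduction; the saturated C3 ketone reacts much faster than the conjugated C9 carbonyl, which is wedged between quaternary C10 and substituted C8. Axial hydride delivery on the face opposite the C10 methyl (the other face is blocked by the axial C4 methyl) gives the equatorial alcohol.

Step 7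
Reactants: 11 hydroxy enone
Product: 12 (2R,4aR,8aS)-1,1,4a,6-tetramethyl-5-methylidene-1,2,3,4,4a,5,8,8a-octahydronaphthalen-2-ol (drimane numbering: 3-hydroxydrima-7,9(11)-diene, 3R,5S,10R)
Conditions: Zn, CH2Br2, TiCl4, THF/CH2Cl2, 0 → 23 °C
Reagents that add atoms: dibromomethane, BrCBr
Why: Lombardo methylenation; the non-basic zinc/titanium methylene reagent converts hindered, enolisable ketones into methylene compounds where a phosphorus ylide would mainly deprotonate the γ-position (C6). The free hydroxyl is tolerated with excess reagent.

Step 8
Reactants: 12 diene alcohol
Product: 14 (2R,4aR,5R,8aS)-5-(hydroxymethyl)-1,1,4a,6-tetramethyl-1,2,3,4,4a,5,8,8a-octahydronaphthalen-2-ol, via B-alkyl-9-BBN adduct 13 (not isolated)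
Conditions: 9-BBN, THF, 0 → 40 °C; then NaOH, H2O2, 0 °C
Reagents that add atoms: hydrogen peroxide, OO
Why: Hydroboration–oxidation with a bulky dialkylborane; 9-BBN adds only to the 1,1-disubstituted exocyclic alkene, boron on C11, and delivers hydrogen to C9 from the face opposite the axial C10 methyl, so C11 ends equatorial on the methyl face (drimane numbering 3R,5S,9R,10R). The trisubstituted C7=C8 alkene is too hindered for this borane, and oxidation proceeds with retention.

Step 9
Reactants: 14 ene-diol
Product: 15 (3R,5S,7S,8R,9R,10R)-7,8-epoxydrimane-3,11-diol (epoxide oxygen on the face opposite the C10 methyl)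
Conditions: m-CPBA, NaHCO3, CH2Cl2, 0 °C
Reagents that add atoms: 3-chloroperoxybenzoic acid, OOC(=O)c1cccc(Cl)c1
Why: Peracid (Prilezhaev) epoxidation of the only alkene; the reagent approaches C7=C8 anti to the axial C10 methyl, which places the oxygen on that face and the C8 methyl on the methyl face, as in the target. The buffer prevents acid opening of the trisubstituted epoxide.

Step 10
Reactants: 15 epoxy-diol
Product: 16 (3R,5S,8S,9R,10R)-drimane-3,8,11-triol
Conditions: LiBHEt3, THF, 0 → 65 °C; aqueous NH4Cl
Reagents that add atoms: none
Why: SN2 hydride opening of a trisubstituted epoxide at its less substituted carbon; triethylborohydride attacks secondary C7 anti to the epoxide oxygen and leaves the C8–O bond untouched, so the tertiary alcohol keeps the configuration set in step 9. The C11 alkoxide–borane adduct carries no hydride, so internal delivery to tertiary C8, a risk with aluminium hydrides, cannot compete.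

Step 11
Reactants: 16 triol; 17 umbelliferone (7-hydroxycoumarin)
Product: 18 7-{[(3R,5S,8S,9R,10R)-3,8-dihydroxydriman-11-yl]oxy}-2H-chromen-2-one
Conditions: PPh3, DIAD, THF, 0 → 23 °C
Reagents that add atoms: none
Why: Mitsunobu etherification; only the primary C11 hydroxyl is activated readily (O3 is a neopentyl-type secondary alcohol, O8 is tertiary), and the phenol of 17 is acidic enough to serve as nucleophile. No stereocentre is touched, and the lactone enters only after all hydride steps.

Step 12
Reactants: 18 diol coumarin ether; 19 angelic acid ((Z)-2-methylbut-2-enoic acid)
Product: 20 target, (3R,5S,8S,9R,10R)-8-hydroxy-11-[(2-oxo-2H-chromen-7-yl)oxy]driman-3-yl (2Z)-2-methylbut-2-enoate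
Conditions: 19, 2,4,6-Cl3C6H2COCl, Et3N, toluene, 23 °C; then 18, 80 °C
Reagents that add atoms: none
Why: Yamaguchi-type mixed-anhydride esterification run without a nucleophilic amine catalyst; the mixed anhydride acylates the secondary C3 alcohol on heating, and the Z geometry is kept because no acylpyridinium intermediate is available to isomerise the angelate to the tiglate. The tertiary C8 hydroxyl does not react.

## Compound list

1 | 4-methylpent-1-en-3-one | C=CC(=O)C(C)C | starting material
2 | 3-(tert-butyldimethylsilyloxy)-4-methylpenta-1,3-diene | C=CC(O[Si](C)(C)C(C)(C)C)=C(C)C | intermediate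
3 | 2,6-dimethyl-1,4-benzoquinone | CC1=CC(=O)C=C(C)C1=O | starting material
4 | cis-fused adduct, (4aS,8aR)-6-(tert-butyldimethylsilyloxy)-2,5,5,8a-tetramethyl-4a,5,8,8a-tetrahydronaphthalene-1,4-dione | CC(C)(C)[Si](C)(C)OC1=CC[C@]2(C)[C@@H](C(=O)C=C(C)C2=O)C1(C)C | intermediate
5 | potassium C5 enolate of 4 | CC(C)(C)[Si](C)(C)OC1=CC[C@]2(C)C(=C([O-])C=C(C)C2=O)C1(C)C.[K+] | intermediate (not isolated)
6 | dienyl triflate, (8aR)-6-(tert-butyldimethylsilyloxy)-2,5,5,8a-tetramethyl-1-oxo-1,5,8,8a-tetrahydronaphthalen-4-yl trifluoromethanesulfonate | CC(C)(C)[Si](C)(C)OC1=CC[C@]2(C)C(=C(OS(=O)(=O)C(F)(F)F)C=C(C)C2=O)C1(C)C | intermediate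
7 | dienone, (8aR)-6-(tert-butyldimethylsilyloxy)-2,5,5,8a-tetramethyl-8,8a-dihydronaphthalen-1(5H)-one | CC(C)(C)[Si](C)(C)OC1=CC[C@]2(C)C(=CC=C(C)C2=O)C1(C)C | intermediate
8 | lithium dienolate (O9–C9=C8–C7=C6, trans H5) | CC(C)(C)[Si](C)(C)OC1=CC[C@]2(C)[C@H](C=CC(C)=C2[O-])C1(C)C.[Li+] | intermediate (not isolated)
9 | deconjugated enone, (4aR,8aR)-6-(tert-butyldimethylsilyloxy)-2,5,5,8a-tetramethyl-4a,5,8,8a-tetrahydronaphthalen-1(2H)-one, both C2 epimers | CC(C)(C)[Si](C)(C)OC1=CC[C@]2(C)[C@H](C=CC(C)C2=O)C1(C)C | intermediate (not isolated)
10 | trans-fused ene-dione, (4aR,8aR)-2,5,5,8a-tetramethyl-4a,5,8,8a-tetrahydronaphthalene-1,6(4H,7H)-dione | O=C1CC[C@]2(C)[C@H](CC=C(C)C2=O)C1(C)C | intermediate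
11 | (4aR,6R,8aR)-6-hydroxy-2,5,5,8a-tetramethyl-4a,5,6,7,8,8a-hexahydronaphthalen-1(4H)-one | O[C@@H]1CC[C@]2(C)[C@H](CC=C(C)C2=O)C1(C)C | intermediate
12 | (2R,4aR,8aS)-1,1,4a,6-tetramethyl-5-methylidene-1,2,3,4,4a,5,8,8a-octahydronaphthalen-2-ol | O[C@@H]1CC[C@]2(C)[C@H](CC=C(C)C2=C)C1(C)C | intermediate
13 | B-(C11-alkyl)-9-borabicyclo[3.3.1]nonane adduct of 12 | O[C@@H]1CC[C@]2(C)[C@H](CC=C(C)[C@H]2CB2C3CCCC2CCC3)C1(C)C | intermediate (not isolated)
14 | (2R,4aR,5R,8aS)-5-(hydroxymethyl)-1,1,4a,6-tetramethyl-1,2,3,4,4a,5,8,8a-octahydronaphthalen-2-ol | O[C@@H]1CC[C@]2(C)[C@H](CC=C(C)[C@H]2CO)C1(C)C | intermediate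
15 | (3R,5S,7S,8R,9R,10R)-7,8-epoxydrimane-3,11-diol | O[C@@H]1CC[C@]2(C)[C@H](C[C@@H]3O[C@]3(C)[C@H]2CO)C1(C)C | intermediate
16 | (3R,5S,8S,9R,10R)-drimane-3,8,11-triol | O[C@@H]1CC[C@]2(C)[C@H](CC[C@](C)(O)[C@H]2CO)C1(C)C | intermediate
17 | umbelliferone (7-hydroxycoumarin) | Oc1ccc2ccc(=O)oc2c1 | starting material
18 | 7-{[(3R,5S,8S,9R,10R)-3,8-dihydroxydriman-11-yl]oxy}-2H-chromen-2-one | O[C@@H]1CC[C@]2(C)[C@H](CC[C@](C)(O)[C@H]2COc2ccc3ccc(=O)oc3c2)C1(C)C | intermediate
19 | angelic acid, (Z)-2-methylbut-2-enoic acid | C/C=C(/C)C(=O)O | starting material
20 | (3R,5S,8S,9R,10R)-8-hydroxy-11-[(2-oxo-2H-chromen-7-yl)oxy]driman-3-yl (2Z)-2-methylbut-2-enoate | C/C=C(/C)C(=O)O[C@@H]1CC[C@]2(C)[C@H](CC[C@](C)(O)[C@H]2COc2ccc3ccc(=O)oc3c2)C1(C)C | target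

## Step count and least certain steps

Total step count: 12. Longest linear sequence: 12 steps (1 → 20); 3, 17 and 19 enter as purchased compounds.

Step 2 (key step, proposed new method). Most likely failure: poor enantioface selection, because the catalyst cannot adopt its usual two-point binding on the methyl-flanked carbonyl and binding on the other carbonyl opposes the sterically enforced orientation. The cycloaddition may also stall because of the cis methyl on the diene terminus, the acidic catalyst may desilylate the diene, or the first bond may form without ring closure. Fallback with known chemistry: 2 and 3 are combined without catalyst (toluene, 100 °C, or CH2Cl2 under about 10 kbar). The thermal regiochemistry of this quinone and sterics lead to the same constitution, giving the racemic cis adduct F1. F1 is resolved by preparative chromatography on a chiral stationary phase (cellulose or amylose carbamate), and the (5S,10R) enantiomer rejoins the route as 4.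

Step 3. Most likely failure: deprotonation of the γ-methyl on C8 in place of the hindered C5 methine, giving the extended dienolate and the wrong triflate. Fallback from 4: Luche reduction (NaBH4, CeCl3·7H2O, MeOH, −78 °C) reduces only the C6 carbonyl, since C9 is shielded by C10 and the C8 methyl, to give the C6 allylic alcohol F2. Mesylation gives the mesylate F3, and DBU eliminates across C5–C6, the only position with a β-hydrogen, to return at dienone 7. If H5 and O6 turn out syn, the Burgess reagent is applied to F2 instead.

Step 5. Most likely failure: first protonation at the unhindered C7 in place of the doubly flanked C5, or protonation of C5 from the methyl face, giving the cis fusion; over-reduction of the carbonyl is a lesser concern. Fallback from 4 through enolate 5: kinetic protonation at −78 °C with a hindered phenol on the face away from the C10 methyl gives the trans-fused epimer F4. Luche reduction gives the C6 alcohol F5 and acetylation the acetate F6. Zn in AcOH then removes the γ-acetoxy group reductively (zinc dienolate, protonation), the acid hydrolyses the silyl enol ether, and the route is rejoined at 10.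

Step 7. Most likely failure: no addition to the C9 carbonyl because of the flanking quaternary C10 and the C8 methyl, or cyclopropanation of the alkene by the zinc carbenoid. Fallback from 11: Me3SiCH2Li with CeCl3 adds the small, non-basic organocerium to the ketone to give the β-hydroxysilane F7. Peterson elimination (KH, THF, or HF, MeCN) returns at 12.

Step 10. Most likely failure: slow or misdirected opening. Trans-diaxial opening would require attack at tertiary C8, so attack at C7 must pass through a twist arrangement next to the axial C8 methyl; elimination to an allylic alcohol or opening at C8 could intervene. Fallback from 14, bypassing 15: Mukaiyama hydration (Co(acac)2, PhSiH3, O2, i-PrOH; then PPh3) forms the tertiary C8 radical by hydrogen-atom transfer to C7, and oxygen is taken up on the face away from the C10 methyl. It returns at 16 and makes no new isolated compound (F0).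

Step 11. Most likely failure: slow substitution at the β-branched C11, which lets O8 cyclise onto the activated C11 (oxetane) or lets the betaine be consumed unproductively. Fallback from 16: the aryl–oxygen bond is made instead of the alkyl–oxygen bond, by palladium-catalysed C–O coupling of the primary alcohol with 7-bromocoumarin (Pd2(dba)3, t-BuBrettPhos, Cs2CO3, toluene, 90 °C). This needs no substitution at C11, returns at 18 and makes no new compound (F0).

## Further compounds

F1 | step 2 | racemic cis adduct (1:1 mixture of 4 and its enantiomer) | CC(C)(C)[Si](C)(C)OC1=CC[C@]2(C)[C@@H](C(=O)C=C(C)C2=O)C1(C)C.CC(C)(C)[Si](C)(C)OC1=CC[C@@]2(C)[C@H](C(=O)C=C(C)C2=O)C1(C)C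
F2 | step 3 | cis-fused C6 allylic alcohol from 4 (5S,10R; C6 epimer as formed) | CC(C)(C)[Si](C)(C)OC1=CC[C@]2(C)[C@@H](C(O)C=C(C)C2=O)C1(C)C
F3 | step 3 | C6 methanesulfonate of F2 | CC(C)(C)[Si](C)(C)OC1=CC[C@]2(C)[C@@H](C(OS(C)(=O)=O)C=C(C)C2=O)C1(C)C
F4 | step 5 | trans-fused C5 epimer of 4 (5R,10R) | CC(C)(C)[Si](C)(C)OC1=CC[C@]2(C)[C@H](C(=O)C=C(C)C2=O)C1(C)C
F5 | step 5 | trans-fused C6 allylic alcohol (C6 epimer as formed) | CC(C)(C)[Si](C)(C)OC1=CC[C@]2(C)[C@H](C(O)C=C(C)C2=O)C1(C)C
F6 | step 5 | trans-fused C6 acetate | CC(C)(C)[Si](C)(C)OC1=CC[C@]2(C)[C@H](C(OC(C)=O)C=C(C)C2=O)C1(C)C
F7 | step 7 | C9 tertiary β-hydroxysilane from 11 (C9 epimer as formed) | O[C@@H]1CC[C@]2(C)[C@H](CC=C(C)C2(O)C[Si](C)(C)C)C1(C)C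
F0 | step 10 | none | none
F0 | step 11 | none | none
A1 | alternative 1 | 3,3-ethylenedioxy-8-hydroxydrim-5-en-11-oic acid, C9 epimer | O1CCOC12CC[C@]3(C)C(=CC[C@](C)(O)[C@@H]3C(=O)O)C2(C)C
A2 | alternative 1 | 6-(5,5-ethylenedioxy-2,6,6-trimethylcyclohex-1-en-1-yl)-4-hydroxy-4-methyltetrahydropyran-2-one | O=C1C[C@@](C)(O)C[C@@H](O1)C1=C(C)CCC2(OCCO2)C1(C)C
A3 | alternative 2 | 5,10-methano (cyclopropane) ketal with 8-silyloxy and 11-hydroxyl groups | O1CCOC12CC[C@]34C[C@@]3(C2)CC[C@](C)(O[Si](C)(C)C(C)(C)C)[C@H]4CO
A4 | alternative 2 | Birch-derived C5=C10 alkene ketal | O1CCOC12CCC3=C(C2)CC[C@](C)(O[Si](C)(C)C(C)(C)C)[C@H]3CO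
A5 | alternative 3 | methyl trans-4,4,10-trimethyl-3,9-dioxodecalin-2-carboxylate | COC(=O)C1C[C@]2(C)[C@H](CCCC2=O)C(C)(C)C1=O
A6 | alternative 3 | 2-methylcyclohex-2-enone | CC1=CCCCC1=O
A7 | alternative 3 | methyl acrylate | C=CC(=O)OC
A8 | alternative 3 | 2-methyl-1-phenoxy-1-(trimethylsilyloxy)prop-1-ene | CC(C)=C(Oc1ccccc1)O[Si](C)(C)C
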